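**Plan**

1. Retrosynthesis: the spiro C–O bond to the naphthalene C8 oxygen is cut first (N,O-ketal back to a 3-hydroxyisoindolinone with a peri-naphthol). Next the lactam is opened (C–N and aryl–C(=O) bonds, back to an ortho-bromoaryl naphthyl ketone, CO and O-benzyl ethanolamine), then the C1–C2 and C3–C4 bonds of the naphthalene, then the aryl–alkyne bond.
2. Enabling feature, with the naphthalene numbered C1 (carries the spiro carbon), C2 (OH), C6 (Me), C8 (ketal O): the phenol ring C1–C4/C4a/C8a has its oxygen at C2 directly beside C1, which bears a ketone-level carbon. This 1-acyl-2-oxy pattern is what a benzopyrylium–ynol ether benzannulation delivers.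
3. Forward order: the tolyl ring (C4a–C8a) is prepared as iodo aldehyde tosylate 8 and a Sonogashira coupling joins the anisyl ring (11). The gold-catalysed benzannulation with benzyloxyethyne then closes the phenol ring and unveils the diaryl ketone (21).
4. Aminocarbonylation closes the lactam ring (24), detosylation frees O8 (25), ketalisation closes the furan ring (27) and hydrogenolysis gives target 28.
5. Stereochemistry: the only stereocentre, the (R)-spiro carbon, is set in the furan-ring closure by a chiral phosphoric acid through its ion pair with the N-acyliminium ion. Both remaining benzyl ethers are then removed under neutral conditions so that the ketal is not re-ionised.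

Key step: step 9

Assumption: the sense of induction of the phosphoric acid cannot be predicted for this substrate; whichever catalyst enantiomer delivers the (R)-ketal, as judged from a first run, would be used.

**Route**

Step 1
Reactants: 1 3-hydroxy-5-methylbenzaldehyde
Product: 2 3-(methoxymethoxy)-5-methylbenzaldehyde
Conditions: MOMCl, iPr2NEt, CH2Cl2, 0 °C to rt
Reagents that add atoms: chloromethyl methyl ether (MOMCl), COCCl
Why: Base-mediated O-alkylation of the phenol (Williamson-type etherification) masks the hydroxyl as a methoxymethyl acetal that tolerates alkyllithiums and serves as an ortho-directing group in the next step.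

Step 2
Reactants: 2 3-(methoxymethoxy)-5-methylbenzaldehyde
Product: 6 2-iodo-3-(methoxymethoxy)-5-methylbenzaldehyde, via lithium alpha-amino alkoxide 3 (not isolated), via C2-lithiated alpha-amino alkoxide 4 (not isolated), via iodinated alpha-amino alkoxide 5 (not isolated)
Conditions: LiN(Me)CH2CH2NMe2 (from MeNHCH2CH2NMe2 and n-BuLi), THF, −20 °C; n-BuLi (3 equiv), −20 °C; I2, −78 °C to rt; aq. NH4Cl/Na2S2O3
Reagents that add atoms: iodine, II
Why: Directed ortho-metalation with in situ aldehyde protection: the lithium amide adds to the formyl group, the chelating alpha-amino alkoxide and the methoxymethoxy group together direct n-BuLi to the shared ortho position C2, and iodine quench followed by aqueous hydrolysis returns the aldehyde.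

Step 3
Reactants: 6 2-iodo-3-(methoxymethoxy)-5-methylbenzaldehyde
Product: 7 3-hydroxy-2-iodo-5-methylbenzaldehyde
Conditions: 3 M aq. HCl, THF, 50 °C
Reagents that add atoms: none
Why: Acid-catalysed hydrolysis of the methoxymethyl acetal frees the phenol while the aryl iodide and the aldehyde are inert.

Step 4
Reactants: 7 3-hydroxy-2-iodo-5-methylbenzaldehyde
Product: 8 3-formyl-2-iodo-5-methylphenyl 4-methylbenzenesulfonate
Conditions: TsCl, Et3N, 4-(dimethylamino)pyridine (cat.), CH2Cl2, 0 °C to rt
Reagents that add atoms: 4-methylbenzenesulfonyl chloride (TsCl), Cc1ccc(cc1)S(=O)(=O)Cl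
Why: O-Sulfonylation of the phenol gives an aryl tosylate whose oxygen is too electron-poor to add to a gold-activated alkyne later and which is inert to Sonogashira conditions at an aryl iodide.

Step 5
Reactants: 9 2-bromo-6-methoxybenzaldehyde
Product: 10 1-bromo-2-ethynyl-3-methoxybenzene
Conditions: dimethyl (1-diazo-2-oxopropyl)phosphonate, K2CO3, MeOH, rt
Reagents that add atoms: dimethyl (1-diazo-2-oxopropyl)phosphonate, COP(=O)(OC)C(=[N+]=[N-])C(C)=O
Why: Seyferth–Gilbert homologation in its Ohira–Bestmann form converts the non-enolisable aryl aldehyde into the terminal alkyne under mild carbonate conditions that leave the aryl bromide untouched.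

Step 6
Reactants: 8 3-formyl-2-iodo-5-methylphenyl 4-methylbenzenesulfonate, 10 1-bromo-2-ethynyl-3-methoxybenzene
Product: 11 2-[(2-bromo-6-methoxyphenyl)ethynyl]-3-formyl-5-methylphenyl 4-methylbenzenesulfonate
Conditions: Pd(PPh3)2Cl2 (2 mol%), CuI (4 mol%), Et3N, THF, rt to 40 °C
Reagents that add atoms: none
Why: Sonogashira coupling: oxidative addition of zerovalent palladium into the electron-poor C–I bond of 8 is much faster than into the C–Br bond of 10 or the C–OTs bond, so only the diarylalkyne should form.

Step 7
Reactants: 12 benzyl alcohol, 13 trichloroethylene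
Product: 16 benzyl (E)-1,2-dichlorovinyl ether, via potassium benzyloxide 14 (not isolated), via dichloroacetylene 15 (not isolated)
Conditions: KH, THF, 0 °C; Cl2C=CHCl, −50 °C to rt
Reagents that add atoms: none
Why: Alkoxide-induced dehydrochlorination of trichloroethylene to dichloroacetylene and anti addition of benzyl alcohol across it is the standard first stage of alkoxyacetylene synthesis and gives the E-dichlorovinyl ether.

Step 8
Reactants: 16 benzyl (E)-1,2-dichlorovinyl ether
Product: 19 benzyloxyethyne, via benzyl chloroethynyl ether 17 (not isolated), via lithium benzyloxyacetylide 18 (not isolated)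
Conditions: n-BuLi (2.4 equiv), THF, −78 to −40 °C; MeOH, −78 °C; used at once as a cold solution
Reagents that add atoms: none
Why: Beta-elimination of HCl by n-BuLi, chlorine–lithium exchange on the chloroalkyne and cold protonation of the acetylide give the terminal ynol ether (alkoxyacetylene synthesis from dichlorovinyl ethers), which is kept cold because benzyl ynol ethers rearrange on warming.

Step 9
Reactants: 11 2-[(2-bromo-6-methoxyphenyl)ethynyl]-3-formyl-5-methylphenyl 4-methylbenzenesulfonate, 19 benzyloxyethyne
Product: 21 (2-bromo-6-methoxyphenyl)[2-(benzyloxy)-6-methyl-8-(tosyloxy)naphthalen-1-yl]methanone, via benzopyrylium trichloroaurate zwitterion 20 (not isolated)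
Conditions: AuCl3 (5 mol%), 4 Å MS, (CH2Cl)2, rt; 19 (3 equiv) added slowly
Reagents that add atoms: none
Why: Proposed new method: gold trichloride activates the diarylalkyne of 11 for 6-endo-dig attack by the formyl oxygen, giving benzopyrylium aurate 20; the nucleophilic CH terminus of ynol ether 19 adds to the former formyl carbon, the resulting ketene-oxonium carbon is captured by the gold-bearing carbon, and the oxa-bridged adduct opens with release of AuCl3 so that the former aldehyde oxygen remains on the former distal alkyne carbon as the diaryl ketone. The closest known reaction type is the AuCl3- or Cu(OTf)2-catalysed formal [4+2] benzannulation of ortho-alkynylbenzaldehydes with aryl- and alkylalkynes to 1-acylnaphthalenes, which has not been established with an alkoxyalkyne as the two-carbon partner. The phenol ring is closed by this stepwise formal [4+2] annulation across the two termini of the pyrylium (new C3–C4 and C1–C2 bonds) followed by aromatising ring opening, and no stereocentre is formed. The required regioselectivity comes from the polarisation of the ynol ether, which places the benzyloxy carbon next to the acyl-bearing carbon just as a terminal alkyne places its substituent in the known reaction. Chemoselectivity rests on the tosylate, which keeps the neighbouring oxygen from cyclising onto the alkyne, on the electron-rich anisyl group, which steers the formyl oxygen to the distal alkyne carbon, and on slow addition of 19 at ambient temperature to outrun aldehyde–ynol ether metathesis and thermal loss of the ynol ether.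

Step 10
Reactants: 21 (2-bromo-6-methoxyphenyl)[2-(benzyloxy)-6-methyl-8-(tosyloxy)naphthalen-1-yl]methanone, 22 2-(benzyloxy)ethan-1-amine
Product: 24 racemic 3-[2-(benzyloxy)-6-methyl-8-(tosyloxy)naphthalen-1-yl]-2-[2-(benzyloxy)ethyl]-3-hydroxy-4-methoxyisoindolin-1-one, via open-chain keto amide 23 (not isolated)
Conditions: Pd(OAc)2 (5 mol%), 4,5-bis(diphenylphosphino)-9,9-dimethylxanthene (10 mol%), CO (1 atm), Et3N, toluene, 90 °C
Reagents that add atoms: carbon monoxide, [C-]#[O+]
Why: Palladium-catalysed aminocarbonylation (oxidative addition at C–Br, CO insertion, aminolysis of the acylpalladium) gives the 2-acylbenzamide, whose NH adds to the neighbouring ketone by ring-chain tautomerism to give the hydroxylactam; the aryl tosylate is inert to this catalyst.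

Step 11
Reactants: 24 racemic 3-[2-(benzyloxy)-6-methyl-8-(tosyloxy)naphthalen-1-yl]-2-[2-(benzyloxy)ethyl]-3-hydroxy-4-methoxyisoindolin-1-one
Product: 25 racemic 3-[2-(benzyloxy)-8-hydroxy-6-methylnaphthalen-1-yl]-2-[2-(benzyloxy)ethyl]-3-hydroxy-4-methoxyisoindolin-1-one
Conditions: KOH, MeOH/THF/H2O, 60 °C; pH 7 buffer work-up
Reagents that add atoms: none
Why: Hydroxide attacks the sulfonyl sulfur (saponification of an aryl sulfonate) and releases the peri naphthol; benzyl ethers, lactam and methyl ether are stable, and the buffered work-up avoids premature acid-mediated closure.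

Step 12
Reactants: 25 racemic 3-[2-(benzyloxy)-8-hydroxy-6-methylnaphthalen-1-yl]-2-[2-(benzyloxy)ethyl]-3-hydroxy-4-methoxyisoindolin-1-one
Product: 27 (R)-3'-(benzyloxy)-2-[2-(benzyloxy)ethyl]-7-methoxy-7'-methylspiro[isoindoline-1,2'-naphtho[1,8-bc]furan]-3-one, via N-acyliminium ion 26 (not isolated)
Conditions: 3,3'-bis(2,4,6-triisopropylphenyl)-1,1'-binaphthyl-2,2'-diyl hydrogen phosphate (10 mol%, the enantiomer that gives 27), 4 Å MS, toluene, 0 °C
Reagents that add atoms: none
Why: Proposed new method: the phosphoric acid ionises the tertiary hydroxylactam to N-acyl ketiminium ion 26, held as a contact ion pair with the chiral phosphate that also hydrogen-bonds the peri naphthol, and the C8 oxygen adds to one face of the iminium carbon in a 5-exo-trig closure of the naphtho[1,8-bc]furan ring, the catalyst pocket choosing the face that gives the (R)-ketal; the closest known reaction types are chiral-phosphoric-acid-catalysed additions of thiols, indoles and hydride donors to ketiminium ions from 3-aryl-3-hydroxyisoindolinones and acid-catalysed asymmetric N,O-acetalisations and spiroketalisations, and only the C8 hydroxyl can close because the other two oxygens are benzylated.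

Step 13
Reactants: 27 (R)-3'-(benzyloxy)-2-[2-(benzyloxy)ethyl]-7-methoxy-7'-methylspiro[isoindoline-1,2'-naphtho[1,8-bc]furan]-3-one
Product: 28 (R)-3'-hydroxy-2-(2-hydroxyethyl)-7-methoxy-7'-methylspiro[isoindoline-1,2'-naphtho[1,8-bc]furan]-3-one
Conditions: H2 (1 atm), Pd/C (10 wt%), EtOAc, rt
Reagents that add atoms: none
Why: Heterogeneous hydrogenolysis cleaves both primary benzyl ethers under neutral conditions, so the acid- and base-sensitive N,O-ketal stereocentre, which is quaternary and shielded from the catalyst surface, should be preserved.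

**Compound list**

1 | 3-hydroxy-5-methylbenzaldehyde | Cc1cc(O)cc(C=O)c1 | starting material
2 | 3-(methoxymethoxy)-5-methylbenzaldehyde | COCOc1cc(C)cc(C=O)c1 | intermediate
3 | lithium {[2-(dimethylamino)ethyl](methyl)amino}[3-(methoxymethoxy)-5-methylphenyl]methanolate | [Li]OC(N(C)CCN(C)C)c1cc(C)cc(OCOC)c1 | intermediate
4 | lithium {[2-(dimethylamino)ethyl](methyl)amino}[2-lithio-3-(methoxymethoxy)-5-methylphenyl]methanolate | [Li]OC(N(C)CCN(C)C)c1cc(C)cc(OCOC)c1[Li] | intermediate
5 | lithium {[2-(dimethylamino)ethyl](methyl)amino}[2-iodo-3-(methoxymethoxy)-5-methylphenyl]methanolate | [Li]OC(N(C)CCN(C)C)c1cc(C)cc(OCOC)c1I | intermediate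
6 | 2-iodo-3-(methoxymethoxy)-5-methylbenzaldehyde | COCOc1cc(C)cc(C=O)c1I | intermediate
7 | 3-hydroxy-2-iodo-5-methylbenzaldehyde | Cc1cc(O)c(I)c(C=O)c1 | intermediate
8 | 3-formyl-2-iodo-5-methylphenyl 4-methylbenzenesulfonate | Cc1ccc(cc1)S(=O)(=O)Oc1cc(C)cc(C=O)c1I | intermediate
9 | 2-bromo-6-methoxybenzaldehyde | COc1cccc(Br)c1C=O | starting material
10 | 1-bromo-2-ethynyl-3-methoxybenzene | COc1cccc(Br)c1C#C | intermediate
11 | 2-[(2-bromo-6-methoxyphenyl)ethynyl]-3-formyl-5-methylphenyl 4-methylbenzenesulfonate | COc1cccc(Br)c1C#Cc1c(C=O)cc(C)cc1OS(=O)(=O)c1ccc(C)cc1 | intermediate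
12 | benzyl alcohol | OCc1ccccc1 | starting material
13 | trichloroethylene | ClC=C(Cl)Cl | starting material
14 | potassium benzyloxide | [K+].[O-]Cc1ccccc1 | intermediate
15 | dichloroacetylene | ClC#CCl | intermediate
16 | benzyl (E)-1,2-dichlorovinyl ether | Cl/C=C(/Cl)OCc1ccccc1 | intermediate
17 | benzyl chloroethynyl ether | ClC#COCc1ccccc1 | intermediate
18 | lithium benzyloxyacetylide | [Li]C#COCc1ccccc1 | intermediate
19 | benzyloxyethyne | C#COCc1ccccc1 | intermediate
20 | [3-(2-bromo-6-methoxyphenyl)-7-methyl-5-(tosyloxy)isochromenylium-4-yl]trichloroaurate (zwitterion) | COc1cccc(Br)c1-c1[o+]cc2cc(C)cc(OS(=O)(=O)c3ccc(C)cc3)c2c1[Au-](Cl)(Cl)Cl | intermediate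
21 | (2-bromo-6-methoxyphenyl)[2-(benzyloxy)-6-methyl-8-(tosyloxy)naphthalen-1-yl]methanone | COc1cccc(Br)c1C(=O)c1c(OCc2ccccc2)ccc2cc(C)cc(OS(=O)(=O)c3ccc(C)cc3)c12 | intermediate
22 | 2-(benzyloxy)ethan-1-amine | NCCOCc1ccccc1 | starting material
23 | N-[2-(benzyloxy)ethyl]-2-[2-(benzyloxy)-6-methyl-8-(tosyloxy)-1-naphthoyl]-3-methoxybenzamide | COc1cccc(C(=O)NCCOCc2ccccc2)c1C(=O)c1c(OCc2ccccc2)ccc2cc(C)cc(OS(=O)(=O)c3ccc(C)cc3)c12 | intermediate
24 | racemic 3-[2-(benzyloxy)-6-methyl-8-(tosyloxy)naphthalen-1-yl]-2-[2-(benzyloxy)ethyl]-3-hydroxy-4-methoxyisoindolin-1-one | COc1cccc2c1C(O)(c1c(OCc3ccccc3)ccc3cc(C)cc(OS(=O)(=O)c4ccc(C)cc4)c13)N(CCOCc1ccccc1)C2=O | intermediate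
25 | racemic 3-[2-(benzyloxy)-8-hydroxy-6-methylnaphthalen-1-yl]-2-[2-(benzyloxy)ethyl]-3-hydroxy-4-methoxyisoindolin-1-one | COc1cccc2c1C(O)(c1c(OCc3ccccc3)ccc3cc(C)cc(O)c13)N(CCOCc1ccccc1)C2=O | intermediate
26 | 1-[2-(benzyloxy)-8-hydroxy-6-methylnaphthalen-1-yl]-2-[2-(benzyloxy)ethyl]-7-methoxy-3-oxo-3H-isoindol-2-ium (cation of the chiral phosphate ion pair) | COc1cccc2c1C(c1c(OCc3ccccc3)ccc3cc(C)cc(O)c13)=[N+](CCOCc1ccccc1)C2=O | intermediate
27 | (R)-3'-(benzyloxy)-2-[2-(benzyloxy)ethyl]-7-methoxy-7'-methylspiro[isoindoline-1,2'-naphtho[1,8-bc]furan]-3-one | COc1cccc2c1[C@@]1(Oc3cc(C)cc4ccc(OCc5ccccc5)c1c34)N(CCOCc1ccccc1)C2=O | intermediate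
28 | (R)-3'-hydroxy-2-(2-hydroxyethyl)-7-methoxy-7'-methylspiro[isoindoline-1,2'-naphtho[1,8-bc]furan]-3-one | COc1cccc2c1[C@@]1(Oc3cc(C)cc4ccc(O)c1c34)N(CCO)C2=O | target

**Step count**

Total steps: 13. Longest linear sequence: 10 steps (1, 2, 3, 4, 6, 9, 10, 11, 12, 13).

**Steps most likely to fail**

1. Step 9 (proposed new method). The Lewis-acidic gold may consume the ynol ether by [2+2] addition/metathesis with the free aldehyde, hydration or oligomerisation before the pyrylium is intercepted, and the crowded pyrylium may react slowly. The fallback uses known reactions and sets out from 11. The pyrylium would be intercepted by water (AuCl3 or AgOTf cat., wet 1,4-dioxane), a known hydration of ortho-alkynylbenzaldehydes, to give the keto aldehyde 3-formyl-2-[2-(2-bromo-6-methoxyphenyl)-2-oxoethyl]-5-methylphenyl 4-methylbenzenesulfonate F1. A Z-selective Horner–Wadsworth–Emmons olefination with ethyl (diphenoxyphosphoryl)acetate (NaH, THF, −78 °C) would give the acrylate ethyl (Z)-3-{2-[2-(2-bromo-6-methoxyphenyl)-2-oxoethyl]-5-methyl-3-(tosyloxy)phenyl}prop-2-enoate F2, in which the ester and the acidic ketone methylene are held cis. KOtBu in THF would then bring about an intramolecular Claisen condensation and aromatising enolisation to the naphthol (2-bromo-6-methoxyphenyl)[2-hydroxy-6-methyl-8-(tosyloxy)naphthalen-1-yl]methanone F3. O-Benzylation (BnBr, K2CO3, DMF) would rejoin the route at 21.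

2. Step 12 (proposed new method). Facial discrimination between the two aryl-flanked faces of the iminium ion may be poor, ring-chain tautomers of 25 may react through different cations, and reversible re-ionisation of the product may erode the enantiomeric purity. The fallback sets out from 25. Closure with an achiral acid (TsOH·H2O cat., CH2Cl2, rt) would give the racemic ketal rac-3'-(benzyloxy)-2-[2-(benzyloxy)ethyl]-7-methoxy-7'-methylspiro[isoindoline-1,2'-naphtho[1,8-bc]furan]-3-one F4. Preparative HPLC on a polysaccharide chiral stationary phase would resolve it into 27 and its antipode (S)-3'-(benzyloxy)-2-[2-(benzyloxy)ethyl]-7-methoxy-7'-methylspiro[isoindoline-1,2'-naphtho[1,8-bc]furan]-3-one F5. The antipode could be re-ionised with the same acid to F4 and recycled. The route is rejoined at 27.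

3. Step 10. Oxidative addition and CO insertion at the bromide beside the tetra-ortho-substituted ketone may be sluggish, and the hot primary amine may attack the tosylate. The fallback sets out from 21. Bromine–magnesium exchange with iPrMgCl·LiCl (THF, −20 °C), assisted by the ortho carbonyl, would give the arylmagnesium chloride [2-{[2-(benzyloxy)-6-methyl-8-(tosyloxy)naphthalen-1-yl]carbonyl}-3-methoxyphenyl]magnesium chloride F6. Carboxylation with CO2 would give the keto acid 2-[2-(benzyloxy)-6-methyl-8-(tosyloxy)-1-naphthoyl]-3-methoxybenzoic acid F7. Condensation of F7 with amine 22 (EDC·HCl, HOBt, CH2Cl2, then warming) would give keto amide 23 and hence hydroxylactam 24, where the route is rejoined.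

**Further compounds**

F1 | step 9 | 3-formyl-2-[2-(2-bromo-6-methoxyphenyl)-2-oxoethyl]-5-methylphenyl 4-methylbenzenesulfonate | COc1cccc(Br)c1C(=O)Cc1c(C=O)cc(C)cc1OS(=O)(=O)c1ccc(C)cc1
F2 | step 9 | ethyl (Z)-3-{2-[2-(2-bromo-6-methoxyphenyl)-2-oxoethyl]-5-methyl-3-(tosyloxy)phenyl}prop-2-enoate | CCOC(=O)/C=C\c1cc(C)cc(OS(=O)(=O)c2ccc(C)cc2)c1CC(=O)c1c(Br)cccc1OC
F3 | step 9 | (2-bromo-6-methoxyphenyl)[2-hydroxy-6-methyl-8-(tosyloxy)naphthalen-1-yl]methanone | COc1cccc(Br)c1C(=O)c1c(O)ccc2cc(C)cc(OS(=O)(=O)c3ccc(C)cc3)c12
F4 | step 12 | rac-3'-(benzyloxy)-2-[2-(benzyloxy)ethyl]-7-methoxy-7'-methylspiro[isoindoline-1,2'-naphtho[1,8-bc]furan]-3-one | COc1cccc2c1C1(Oc3cc(C)cc4ccc(OCc5ccccc5)c1c34)N(CCOCc1ccccc1)C2=O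
F5 | step 12 | (S)-3'-(benzyloxy)-2-[2-(benzyloxy)ethyl]-7-methoxy-7'-methylspiro[isoindoline-1,2'-naphtho[1,8-bc]furan]-3-one | COc1cccc2c1[C@]1(Oc3cc(C)cc4ccc(OCc5ccccc5)c1c34)N(CCOCc1ccccc1)C2=O
F6 | step 10 | [2-{[2-(benzyloxy)-6-methyl-8-(tosyloxy)naphthalen-1-yl]carbonyl}-3-methoxyphenyl]magnesium chloride | COc1cccc([Mg]Cl)c1C(=O)c1c(OCc2ccccc2)ccc2cc(C)cc(OS(=O)(=O)c3ccc(C)cc3)c12
F7 | step 10 | 2-[2-(benzyloxy)-6-methyl-8-(tosyloxy)-1-naphthoyl]-3-methoxybenzoic acid | COc1cccc(C(=O)O)c1C(=O)c1c(OCc2ccccc2)ccc2cc(C)cc(OS(=O)(=O)c3ccc(C)cc3)c12
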